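The dimer is cut at the C4–C6' interflavan bond into a C4-activated epigallocatechin gallate electrophile and an 8-bromo gallocatechin nucleophile, both drawn from one flav-2-ene. That flavene arises by closing pyran ring C between C2 and C3, the bond that in the upper unit joins the galloyloxy carbon to the ring B carbon: the O1–C2(ring B) unit is read as a masked gallate ester of the ring A phenol, and C3–C4 as an ortho-allyl group. In one operation the titanium methylidene Cp2Ti=CH2 turns the ester carbonyl into an enol ether and closes the pyran by enol ether–olefin metathesis, giving C2=C3 ready for reagent-controlled hydroboration. The precursor is 2-allyl-3,5-bis(benzyloxy)phenyl 3,4,5-tris(benzyloxy)benzoate.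

Key step: step 4

Remark: C4 of 13 and 14 is drawn 4β (trans to O3), as expected from the DDQ step; its configuration is immaterial because C4 is ionised in step 11.

**Route**

Step 1
Reactants: 1 3,5-bis(benzyloxy)phenol
Product: 2 1-(allyloxy)-3,5-bis(benzyloxy)benzene
Conditions: allyl bromide, K2CO3, acetone, reflux
Reagents that add atoms: allyl bromide, C=CCBr
Why: Williamson etherification of the single free phenol should proceed cleanly; no stereocentre is involved.

Step 2
Reactants: 2 1-(allyloxy)-3,5-bis(benzyloxy)benzene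
Product: 4 2-allyl-3,5-bis(benzyloxy)phenol, via ortho-allyl cyclohexadienone 3 (not isolated)
Conditions: N,N-diethylaniline, 190 °C
Reagents that add atoms: none
Why: Aromatic Claisen rearrangement ([3,3]) should deliver the allyl group to either of the two equivalent ortho carbons, and tautomerisation of dienone 3 restores the phenol; the benzyl ethers tolerate the heat.

Step 3
Reactants: 4 2-allyl-3,5-bis(benzyloxy)phenol; 5 3,4,5-tris(benzyloxy)benzoic acid
Product: 6 2-allyl-3,5-bis(benzyloxy)phenyl 3,4,5-tris(benzyloxy)benzoate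
Conditions: DCC, DMAP (cat.), CH2Cl2, rt
Reagents that add atoms: none
Why: Steglich esterification should acylate the hindered phenol through the acylpyridinium species; nothing else in 4 or 5 is nucleophilic.

Step 4
Reactants: 6 2-allyl-3,5-bis(benzyloxy)phenyl 3,4,5-tris(benzyloxy)benzoate
Product: 8 5,7-bis(benzyloxy)-2-[3,4,5-tris(benzyloxy)phenyl]-4H-chromene, via acyclic enol ether 7 (not isolated)
Conditions: Cp2Ti(μ-CH2)(μ-Cl)AlMe2 (Tebbe reagent, 4 equiv), pyridine (cat.), THF, 0 °C to rt, then reflux under dilution; aq NaOH quench, basic Al2O3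
Reagents that add atoms: none
Why: Cp2Ti=CH2 released from Cp2Ti(μ-CH2)(μ-Cl)AlMe2 should add [2+2] to the ester carbonyl and cyclorevert to the 1,1-disubstituted enol ether 7 with loss of Cp2Ti=O; on heating, further Cp2Ti=CH2 should engage the terminal allyl olefin and, through a titanacyclobutane and loss of ethylene, give the alkylidene Cp2Ti=CHCH2Ar at C3, which adds across the enol ether C=CH2 and cycloreverts to the C2=C3 double bond. The closest known reaction type is the titanium-mediated cyclization of olefinic esters to cyclic enol ethers, that is, carbonyl olefination followed by enol ether–olefin ring-closing metathesis. The one ring closed is the six-membered pyran (ring C), formed by ring-closing metathesis between the enol ether and allyl termini, which the aromatic C4a–C8a bond holds ortho to each other. No stereocentre is created: C2 and C3 emerge as a planar trisubstituted enol ether, which is what allows both to be set together by reagent control in step 5. The step needs chemoselective methylenation of the aryl ester (benzyl ethers are inert) and cyclization in preference to allyl isomerisation or oligomerisation, which the ortho geometry and dilution should secure, while the basic quench protects the acid-labile 4H-chromene.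

Step 5
Reactants: 8 5,7-bis(benzyloxy)-2-[3,4,5-tris(benzyloxy)phenyl]-4H-chromene
Product: 10 (2R,3S)-5,7-bis(benzyloxy)-2-[3,4,5-tris(benzyloxy)phenyl]chroman-3-ol (penta-O-benzyl-(+)-gallocatechin), via flavan-3-yl(isopinocampheyl)borane 9 (not isolated)
Conditions: IpcBH2 (from (+)-α-pinene), THF, −25 °C; then NaOH, H2O2, 0 °C to rt
Reagents that add atoms: hydrogen peroxide, OO
Why: Asymmetric hydroboration–oxidation: ring oxygen and aryl group both direct boron to C3, syn addition of H (C2) and B (C3) followed by oxidation with retention gives the 2,3-trans alcohol, and the isopinocampheyl group should select the alkene face that leads to (2R,3S), by analogy with the (1S,2R)-trans-2-arylcycloalkanols that this enantiomer of the reagent is known to give from 1-arylcycloalkenes.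

Step 6
Reactants: 10 (2R,3S)-5,7-bis(benzyloxy)-2-[3,4,5-tris(benzyloxy)phenyl]chroman-3-ol
Product: 11 (2R)-5,7-bis(benzyloxy)-2-[3,4,5-tris(benzyloxy)phenyl]chroman-3-one
Conditions: Dess–Martin periodinane, wet CH2Cl2, rt
Reagents that add atoms: none
Why: Dess–Martin oxidation under neutral conditions should give the flavan-3-one without enolising the C2 stereocentre.

Step 7
Reactants: 11 (2R)-5,7-bis(benzyloxy)-2-[3,4,5-tris(benzyloxy)phenyl]chroman-3-one
Product: 12 (2R,3R)-5,7-bis(benzyloxy)-2-[3,4,5-tris(benzyloxy)phenyl]chroman-3-ol (penta-O-benzyl-(−)-epigallocatechin)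
Conditions: LiBH(s-Bu)3 (L-Selectride), LiBr, THF, −78 °C; then H2O
Reagents that add atoms: none
Why: Diastereoselective ketone reduction: the bulky hydride should attack from the equatorial direction to give the axial 3-OH cis to the equatorial C2 aryl group (2R,3R), and the low temperature keeps C2 from epimerising.

Step 8
Reactants: 12 (2R,3R)-5,7-bis(benzyloxy)-2-[3,4,5-tris(benzyloxy)phenyl]chroman-3-ol
Product: 13 (2R,3R,4S)-5,7-bis(benzyloxy)-4-(2-ethoxyethoxy)-2-[3,4,5-tris(benzyloxy)phenyl]chroman-3-ol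
Conditions: DDQ, 2-ethoxyethanol, CH2Cl2, rt
Reagents that add atoms: 2-ethoxyethanol, CCOCCO
Why: Benzylic oxidation by hydride abstraction: DDQ should remove hydride from C4, which the 5,7-dialkoxy ring A activates far more than any benzyl ether CH2, and the alcohol should trap the cation trans to the 3-OH.

Step 9
Reactants: 13 (2R,3R,4S)-5,7-bis(benzyloxy)-4-(2-ethoxyethoxy)-2-[3,4,5-tris(benzyloxy)phenyl]chroman-3-ol; 5 3,4,5-tris(benzyloxy)benzoic acid
Product: 14 (2R,3R,4S)-5,7-bis(benzyloxy)-4-(2-ethoxyethoxy)-2-[3,4,5-tris(benzyloxy)phenyl]chroman-3-yl 3,4,5-tris(benzyloxy)benzoate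
Conditions: DCC, DMAP, CH2Cl2, rt
Reagents that add atoms: none
Why: Steglich esterification of the only free hydroxyl should install the gallate with retention at C3, and the non-acidic medium leaves the C4 ether intact.

Step 10
Reactants: 10 (2R,3S)-5,7-bis(benzyloxy)-2-[3,4,5-tris(benzyloxy)phenyl]chroman-3-ol
Product: 15 (2R,3S)-8-bromo-5,7-bis(benzyloxy)-2-[3,4,5-tris(benzyloxy)phenyl]chroman-3-ol
Conditions: NBS, CH2Cl2, −78 °C to rt
Reagents that add atoms: N-bromosuccinimide, O=C1CCC(=O)N1Br
Why: Electrophilic aromatic bromination of ring A should occur at C8, the more accessible and more reactive position of benzylated flavan-3-ols, leaving C6 as the only nucleophilic site for the coupling.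

Step 11
Reactants: 14 (2R,3R,4S)-5,7-bis(benzyloxy)-4-(2-ethoxyethoxy)-2-[3,4,5-tris(benzyloxy)phenyl]chroman-3-yl 3,4,5-tris(benzyloxy)benzoate; 15 (2R,3S)-8-bromo-5,7-bis(benzyloxy)-2-[3,4,5-tris(benzyloxy)phenyl]chroman-3-ol (3 equiv)
Product: 16 [5,7,3',4',5'-penta-O-benzyl-3-O-(3,4,5-tri-O-benzylgalloyl)epigallocatechin]-(4β→6)-[8-bromo-5,7,3',4',5'-penta-O-benzylgallocatechin]
Conditions: TMSOTf (cat.), CH2Cl2, −78 to −40 °C
Reagents that add atoms: none
Why: Lewis-acid-promoted Friedel–Crafts alkylation: ionisation of the C4 ether should give a ring A-stabilised benzylic cation whose α face is shielded by the participating 3-O-acyl group, so C6 of 15 (C8 blocked by bromine) attacks from the β face and sets C4 as 4β (3,4-trans).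

Step 12
Reactants: 16 [5,7,3',4',5'-penta-O-benzyl-3-O-(3,4,5-tri-O-benzylgalloyl)epigallocatechin]-(4β→6)-[8-bromo-5,7,3',4',5'-penta-O-benzylgallocatechin]
Product: 17 epigallocatechin 3-O-gallate-(4β→6)-gallocatechin (upper unit 2R,3R,4S; lower unit 2R,3S)
Conditions: H2 (1 atm), Pd(OH)2/C, Et3N (1.1 equiv), THF/MeOH/H2O, rt
Reagents that add atoms: none
Why: Catalytic hydrogenolysis should cleave all thirteen benzyl ethers and the aryl C–Br bond while leaving the gallate ester, the interflavan bond and all five stereocentres untouched, the amine neutralising HBr that would otherwise cleave the acid-labile C4–C6' bond.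

**Compound list**

1 | 3,5-bis(benzyloxy)phenol | Oc1cc(OCc2ccccc2)cc(OCc2ccccc2)c1 | starting material
2 | 1-(allyloxy)-3,5-bis(benzyloxy)benzene | C=CCOc1cc(OCc2ccccc2)cc(OCc2ccccc2)c1 | intermediate
3 | 6-allyl-3,5-bis(benzyloxy)cyclohexa-2,4-dien-1-one (racemic transient dienone) | O=C1C(CC=C)C(OCc2ccccc2)=CC(OCc2ccccc2)=C1 | intermediate
4 | 2-allyl-3,5-bis(benzyloxy)phenol | C=CCc1c(O)cc(OCc2ccccc2)cc1OCc1ccccc1 | intermediate
5 | 3,4,5-tris(benzyloxy)benzoic acid | O=C(O)c1cc(OCc2ccccc2)c(OCc2ccccc2)c(OCc2ccccc2)c1 | starting material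
6 | 2-allyl-3,5-bis(benzyloxy)phenyl 3,4,5-tris(benzyloxy)benzoate | C=CCc1c(OC(=O)c2cc(OCc3ccccc3)c(OCc3ccccc3)c(OCc3ccccc3)c2)cc(OCc2ccccc2)cc1OCc1ccccc1 | intermediate
7 | 2-allyl-3,5-bis(benzyloxy)phenyl 1-[3,4,5-tris(benzyloxy)phenyl]vinyl ether (transient acyclic enol ether) | C=CCc1c(OC(=C)c2cc(OCc3ccccc3)c(OCc3ccccc3)c(OCc3ccccc3)c2)cc(OCc2ccccc2)cc1OCc1ccccc1 | intermediate
8 | 5,7-bis(benzyloxy)-2-[3,4,5-tris(benzyloxy)phenyl]-4H-chromene | C1(c2cc(OCc3ccccc3)c(OCc3ccccc3)c(OCc3ccccc3)c2)=CCc2c(OCc3ccccc3)cc(OCc3ccccc3)cc2O1 | intermediate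
9 | [(2S,3S)-5,7-bis(benzyloxy)-2-[3,4,5-tris(benzyloxy)phenyl]chroman-3-yl](isopinocampheyl)borane, isopinocampheyl group from (+)-α-pinene (same spatial arrangement at C2 and C3 as in 10; the C2 descriptor reads S only because boron ranks below carbon) | C[C@H]1[C@H](B[C@H]2Cc3c(OCc4ccccc4)cc(OCc4ccccc4)cc3O[C@@H]2c2cc(OCc3ccccc3)c(OCc3ccccc3)c(OCc3ccccc3)c2)C[C@@H]2C[C@H]1C2(C)C | intermediate
10 | (2R,3S)-5,7-bis(benzyloxy)-2-[3,4,5-tris(benzyloxy)phenyl]chroman-3-ol | O[C@H]1Cc2c(OCc3ccccc3)cc(OCc3ccccc3)cc2O[C@@H]1c1cc(OCc2ccccc2)c(OCc2ccccc2)c(OCc2ccccc2)c1 | intermediate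
11 | (2R)-5,7-bis(benzyloxy)-2-[3,4,5-tris(benzyloxy)phenyl]chroman-3-one | O=C1Cc2c(OCc3ccccc3)cc(OCc3ccccc3)cc2O[C@@H]1c1cc(OCc2ccccc2)c(OCc2ccccc2)c(OCc2ccccc2)c1 | intermediate
12 | (2R,3R)-5,7-bis(benzyloxy)-2-[3,4,5-tris(benzyloxy)phenyl]chroman-3-ol | O[C@@H]1Cc2c(OCc3ccccc3)cc(OCc3ccccc3)cc2O[C@@H]1c1cc(OCc2ccccc2)c(OCc2ccccc2)c(OCc2ccccc2)c1 | intermediate
13 | (2R,3R,4S)-5,7-bis(benzyloxy)-4-(2-ethoxyethoxy)-2-[3,4,5-tris(benzyloxy)phenyl]chroman-3-ol | O[C@@H]1[C@@H](OCCOCC)c2c(OCc3ccccc3)cc(OCc3ccccc3)cc2O[C@@H]1c1cc(OCc2ccccc2)c(OCc2ccccc2)c(OCc2ccccc2)c1 | intermediate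
14 | (2R,3R,4S)-5,7-bis(benzyloxy)-4-(2-ethoxyethoxy)-2-[3,4,5-tris(benzyloxy)phenyl]chroman-3-yl 3,4,5-tris(benzyloxy)benzoate | O=C(O[C@@H]1[C@@H](OCCOCC)c2c(OCc3ccccc3)cc(OCc3ccccc3)cc2O[C@@H]1c1cc(OCc2ccccc2)c(OCc2ccccc2)c(OCc2ccccc2)c1)c1cc(OCc2ccccc2)c(OCc2ccccc2)c(OCc2ccccc2)c1 | intermediate
15 | (2R,3S)-8-bromo-5,7-bis(benzyloxy)-2-[3,4,5-tris(benzyloxy)phenyl]chroman-3-ol | O[C@H]1Cc2c(OCc3ccccc3)cc(OCc3ccccc3)c(Br)c2O[C@@H]1c1cc(OCc2ccccc2)c(OCc2ccccc2)c(OCc2ccccc2)c1 | intermediate
16 | [5,7,3',4',5'-penta-O-benzyl-3-O-(3,4,5-tri-O-benzylgalloyl)epigallocatechin]-(4β→6)-[8-bromo-5,7,3',4',5'-penta-O-benzylgallocatechin] | O=C(O[C@@H]1[C@@H](c2c(OCc3ccccc3)c(Br)c3c(c2OCc2ccccc2)C[C@H](O)[C@@H](c2cc(OCc4ccccc4)c(OCc4ccccc4)c(OCc4ccccc4)c2)O3)c2c(OCc3ccccc3)cc(OCc3ccccc3)cc2O[C@@H]1c1cc(OCc2ccccc2)c(OCc2ccccc2)c(OCc2ccccc2)c1)c1cc(OCc2ccccc2)c(OCc2ccccc2)c(OCc2ccccc2)c1 | intermediate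
17 | epigallocatechin 3-O-gallate-(4β→6)-gallocatechin | O=C(O[C@@H]1[C@@H](c2c(O)cc3c(c2O)C[C@H](O)[C@@H](c2cc(O)c(O)c(O)c2)O3)c2c(O)cc(O)cc2O[C@@H]1c1cc(O)c(O)c(O)c1)c1cc(O)c(O)c(O)c1 | target

**Count and risks**

Total step count: 12. Longest linear sequence: 11 steps (steps 1 to 9, then 11 and 12); the nucleophile branch (step 10) leaves the main line at compound 10.

The three steps most likely to fail, each with its fallback:

Risk 1 (step 4): the titanium methylidene may stop after carbonyl olefination because metathesis onto the hindered 1,1-disubstituted enol ether is slow, or the aluminium Lewis acid may isomerise the allyl group and degrade the enol ethers on prolonged heating. Fallback for step 4: the two events are separated and the ring closure is handed to a ruthenium carbene. Setting out from 6, Cp2TiMe2 (toluene, 70 °C, dark) should give the enol ether 7, now isolated by filtration through basic Al2O3. Ring-closing metathesis with second-generation Grubbs catalyst (H2IMes)(PCy3)Cl2Ru=CHPh (toluene, 70 °C, high dilution) should then close C2=C3 and come back to the route at 8. This fallback makes no compound outside the compound list, which the line F0 records.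

Risk 2 (step 5): facial discrimination by the chiral borane may be insufficient or of the opposite sense on this bulky enol ether, or the β-aryloxy borane may undergo β-elimination and open ring C. Fallback for step 5: absolute configuration is taken from a catalyst and from the chiral pool instead. Setting out from 8, BH3·SMe2 then NaOH/H2O2 should give the racemic trans alcohol (±)-trans-5,7-bis(benzyloxy)-2-[3,4,5-tris(benzyloxy)phenyl]chroman-3-ol F1, whose SMILES below shows the 2S,3R antipode as a stand-in for the racemate. Dess–Martin oxidation of F1 should give the racemic ketone (±)-5,7-bis(benzyloxy)-2-[3,4,5-tris(benzyloxy)phenyl]chroman-3-one F2. Transfer hydrogenation with dynamic kinetic resolution (RuCl(p-cymene)[TsDPEN], whichever enantiomer delivers the 3R carbinol, HCO2H/Et3N) should reduce the rapidly enolising F2 to the cis alcohol and come back to the route at 12. The nucleophile branch is then fed by commercial (2R,3S)-(+)-gallocatechin F3, whose perbenzylation with benzyl bromide and K2CO3 in DMF comes back to the route at 10.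

Risk 3 (step 11): the cation from 14 may be intercepted by ring A of a second molecule of 14, which is more nucleophilic than the bromine-deactivated 15, so that oligomerisation outruns the cross-coupling. Fallback for step 11: the electrophile is bromine-capped as well. Setting out from 14, NBS (CH2Cl2, −78 °C) should give the bromo electrophile (2R,3R,4S)-8-bromo-5,7-bis(benzyloxy)-4-(2-ethoxyethoxy)-2-[3,4,5-tris(benzyloxy)phenyl]chroman-3-yl 3,4,5-tris(benzyloxy)benzoate F4. TMSOTf-promoted coupling of F4 with 15 should give the dibromo dimer [8-bromo-5,7,3',4',5'-penta-O-benzyl-3-O-(3,4,5-tri-O-benzylgalloyl)epigallocatechin]-(4β→6)-[8-bromo-5,7,3',4',5'-penta-O-benzylgallocatechin] F5. Hydrogenolysis of F5 under the conditions of step 12 should remove both bromine atoms with the benzyl groups and come back to the route at 17.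

Further compounds

F0 | step 4 | none | none
F1 | step 5 | (±)-trans-5,7-bis(benzyloxy)-2-[3,4,5-tris(benzyloxy)phenyl]chroman-3-ol | O[C@@H]1Cc2c(OCc3ccccc3)cc(OCc3ccccc3)cc2O[C@H]1c1cc(OCc2ccccc2)c(OCc2ccccc2)c(OCc2ccccc2)c1
F2 | step 5 | (±)-5,7-bis(benzyloxy)-2-[3,4,5-tris(benzyloxy)phenyl]chroman-3-one | O=C1Cc2c(OCc3ccccc3)cc(OCc3ccccc3)cc2OC1c1cc(OCc2ccccc2)c(OCc2ccccc2)c(OCc2ccccc2)c1
F3 | step 5 | (2R,3S)-(+)-gallocatechin | O[C@H]1Cc2c(O)cc(O)cc2O[C@@H]1c1cc(O)c(O)c(O)c1
F4 | step 11 | (2R,3R,4S)-8-bromo-5,7-bis(benzyloxy)-4-(2-ethoxyethoxy)-2-[3,4,5-tris(benzyloxy)phenyl]chroman-3-yl 3,4,5-tris(benzyloxy)benzoate | O=C(O[C@@H]1[C@@H](OCCOCC)c2c(OCc3ccccc3)cc(OCc3ccccc3)c(Br)c2O[C@@H]1c1cc(OCc2ccccc2)c(OCc2ccccc2)c(OCc2ccccc2)c1)c1cc(OCc2ccccc2)c(OCc2ccccc2)c(OCc2ccccc2)c1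
F5 | step 11 | [8-bromo-5,7,3',4',5'-penta-O-benzyl-3-O-(3,4,5-tri-O-benzylgalloyl)epigallocatechin]-(4β→6)-[8-bromo-5,7,3',4',5'-penta-O-benzylgallocatechin] | O=C(O[C@@H]1[C@@H](c2c(OCc3ccccc3)c(Br)c3c(c2OCc2ccccc2)C[C@H](O)[C@@H](c2cc(OCc4ccccc4)c(OCc4ccccc4)c(OCc4ccccc4)c2)O3)c2c(OCc3ccccc3)cc(OCc3ccccc3)c(Br)c2O[C@@H]1c1cc(OCc2ccccc2)c(OCc2ccccc2)c(OCc2ccccc2)c1)c1cc(OCc2ccccc2)c(OCc2ccccc2)c(OCc2ccccc2)c1
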